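**Retrosynthetic overview**
1. Target ⇐ lipase acetylation of the C15 alcohol; C17 acid ⇐ Pd hydroxycarbonylation of the C7=C8 enol triflate of an 8-ketone; C12–C13 ⇐ B-alkyl Suzuki coupling of a 9-vinyl group with the (E)-enol triflate of methyl acetoacetate.
2. Ring B (9-vinyl-8-ketone 14) ⇐ key step: semipinacol ring expansion, cyclopentanol → cyclohexanone, of the chloroallyl adduct of trans-hydrindanone 10; quaternary C10 migrates and the C9–C10 bond forms.
3. Ring A (10) ⇐ ring-closing metathesis/hydrogenation of the trans-2-allyl-3-(1,1-dimethylallyl)cyclopentanone 8.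
4. 8 ⇐ enantioselective conjugate reverse-prenylation of 2-methylcyclopent-2-en-1-one (sets C5), then enolate allylation anti to it (sets C10).
5. Ring order: purchased five-membered ring → ring A by metathesis → ring B by one-carbon expansion of the five-membered ring.

Assumption: 1,3-dichloroprop-1-ene is used as the commercial E/Z mixture; labdane numbers (C5, C9, C10, C17) are used in the comments. Target configuration read from the SMILES: 5S,9R,10S, 13E (trans-decalin, 9β side chain).

Step 1
Reactants: 1 1-chloro-3-methylbut-2-ene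
Product: 3 trimethyl(3-methylbut-2-en-1-yl)silane, via prenylmagnesium chloride 2 (not isolated)
Conditions: Mg, Me3SiCl, THF, 0 → 25 °C
Reagents that add atoms: chlorotrimethylsilane, C[Si](C)(C)Cl
Why: Barbier-type Grignard formation with in situ silylation; the allylic Grignard is silylated at its unhindered primary terminus, giving the γ,γ-dimethylallylsilane needed for SE2′ transfer of a 1,1-dimethylallyl group.

Step 2
Reactants: 4 2-methylcyclopent-2-en-1-one; 3 trimethyl(3-methylbut-2-en-1-yl)silane; 5 3-bromoprop-1-ene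
Product: 8 (2S,3S)-2-methyl-3-(2-methylbut-3-en-2-yl)-2-(prop-2-en-1-yl)cyclopentan-1-one, via silyl enol ether 6 (not isolated), via lithium enolate 7 (not isolated)
Conditions: chiral imidodiphosphorimidate (IDPi) Brønsted acid (2 mol%), toluene, −40 °C; then MeLi, THF, 0 °C; then 5, DMPU, −78 → 0 °C
Reagents that add atoms: none
Why: Proposed new method: the IDPi acid is silylated by 3 to a chiral silylium ion pair that activates the enone as a silyloxyallyl cation inside the confined counter-anion; γ-attack (SE2′) of the prenylsilane on one enantioface forms C4–C5, the gem-dimethyl quaternary carbon and the C5 stereocentre, and silyl transfer to oxygen releases regiodefined enol ether 6 and turns the catalyst over (the catalyst antipode is chosen to give (3S)-6). Closest known reactions are IDPi-catalysed Hosomi–Sakurai allylation of aldehydes and Mukaiyama–Michael additions, and racemic Me3SiNTf2-catalysed conjugate allylation. MeLi then unmasks lithium enolate 7, which is allylated anti to the bulky C3 group (enolate alkylation), setting quaternary C10 trans.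

Step 3
Reactants: 8 (2S,3S)-2-methyl-3-(2-methylbut-3-en-2-yl)-2-(prop-2-en-1-yl)cyclopentan-1-one
Product: 10 (3aS,7aS)-4,4,7a-trimethyloctahydro-1H-inden-1-one, via bicyclic alkene 9 (not isolated)
Conditions: second-generation Grubbs catalyst RuCl2(=CHPh)(H2IMes)(PCy3) (3 mol%), CH2Cl2, 40 °C; then Pd/C, H2 (1 atm), 25 °C
Reagents that add atoms: none
Why: Ring-closing metathesis of the two trans-disposed terminal alkenes closes ring A with loss of ethene, and heterogeneous hydrogenation saturates the new disubstituted alkene; no stereocentre is touched, so the ring fusion stays trans as set in step 2.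

Step 4
Reactants: 10 (3aS,7aS)-4,4,7a-trimethyloctahydro-1H-inden-1-one; 11 1,3-dichloroprop-1-ene
Product: 14 (1R,4aS,8aS)-1-ethenyl-5,5,8a-trimethyloctahydronaphthalen-2(1H)-one, via chloroallylzinc chloride 12 (not isolated), via zinc chlorohydrin alkoxide 13 (not isolated)
Conditions: Zn dust, LiCl, THF, 0 → 25 °C; then Et2AlCl, CH2Cl2, −78 → 0 °C
Reagents that add atoms: none
Why: Proposed new method: Barbier γ-chloroallylation (the allylzinc adds through its chlorine-bearing carbon in a six-membered transition state) gives the metal alkoxide of an α-hydroxy allylic chloride; Et2AlCl ionises the allylic C–Cl bond and the anti-periplanar, fully substituted C7a–C1 bond (C10) migrates to the proximal allyl terminus as the alkoxide collapses to the ketone. This semipinacol ring expansion forms C9–C10 and ring B with retention at C10; the quaternary carbon out-migrates the CH2, and any vinyl epoxide formed converges under the Lewis acid. The new α-vinyl centre C9 is epimerisable and settles as the equatorial (1R) epimer in step 6. Closest known reactions are the Sisti halohydrin-alkoxide ring enlargement, the Tsuchihashi–Suzuki organoaluminium rearrangement of α-hydroxy sulfonates, and palladium π-allyl Wagner–Meerwein expansions of strained cycloalkanols.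

Step 5
Reactants: 15 methyl 3-oxobutanoate
Product: 17 methyl (E)-3-{[(trifluoromethyl)sulfonyl]oxy}but-2-enoate, via tetramethylammonium enolate 16 (not isolated)
Conditions: Tf2O, aq. Me4NOH, toluene, 0 → 25 °C
Reagents that add atoms: trifluoromethanesulfonic anhydride, O=S(=O)(OS(=O)(=O)C(F)(F)F)C(F)(F)F
Why: Stereoselective enol triflation of a β-keto ester; the non-chelated ammonium enolate is (E) and is O-sulfonylated with retention, fixing the later 13E geometry.

Step 6
Reactants: 14 (1R,4aS,8aS)-1-ethenyl-5,5,8a-trimethyloctahydronaphthalen-2(1H)-one; 17 methyl (E)-3-{[(trifluoromethyl)sulfonyl]oxy}but-2-enoate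
Product: 19 methyl (E)-3-methyl-5-[(1R,4aS,8aS)-5,5,8a-trimethyl-2-oxodecahydronaphthalen-1-yl]pent-2-enoate, via alkylborane 18 (not isolated)
Conditions: 9-BBN-H, THF, 0 → 25 °C; then 17, Pd(dppf)Cl2 (5 mol%), AsPh3, aq. K3PO4, DMF, 25 → 45 °C
Reagents that add atoms: none
Why: Anti-Markovnikov hydroboration of the terminal vinyl group (much faster than reduction of the hindered ketone), then B-alkyl Suzuki–Miyaura coupling with retention of the enol triflate geometry forms C12–C13 and the 13E alkene; the phosphate base equilibrates C9 to the equatorial (1R) epimer.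

Step 7
Reactants: 19 methyl (E)-3-methyl-5-[(1R,4aS,8aS)-5,5,8a-trimethyl-2-oxodecahydronaphthalen-1-yl]pent-2-enoate
Product: 21 methyl (E)-3-methyl-5-[(1R,4aS,8aS)-5,5,8a-trimethyl-2-{[(trifluoromethyl)sulfonyl]oxy}-1,4,4a,5,6,7,8,8a-octahydronaphthalen-1-yl]pent-2-enoate, via potassium enolate 20 (not isolated)
Conditions: KN(SiMe3)2, THF, −78 °C; then PhNTf2, −78 → −20 °C
Reagents that add atoms: N-phenylbis(trifluoromethanesulfonimide), O=S(=O)(N(c1ccccc1)S(=O)(=O)C(F)(F)F)C(F)(F)F
Why: Kinetic enolisation of the 2-substituted cyclohexanone at the open CH2 (C7) rather than the tertiary C9–H next to the quaternary carbon, then O-triflation (kinetic enol triflate formation); the ketone is more acidic than the enoate γ-hydrogens, and C9 is not touched.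

Step 8
Reactants: 21 methyl (E)-3-methyl-5-[(1R,4aS,8aS)-5,5,8a-trimethyl-2-{[(trifluoromethyl)sulfonyl]oxy}-1,4,4a,5,6,7,8,8a-octahydronaphthalen-1-yl]pent-2-enoate
Product: 22 (1R,4aS,8aS)-1-[(E)-5-hydroxy-3-methylpent-3-en-1-yl]-5,5,8a-trimethyl-1,4,4a,5,6,7,8,8a-octahydronaphthalen-2-yl trifluoromethanesulfonate
Conditions: i-Bu2AlH, CH2Cl2, −78 °C
Reagents that add atoms: none
Why: 1,2-Reduction of the conjugated methyl ester to the allylic alcohol with alkene geometry unchanged; the vinyl triflate is inert at −78 °C.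

Step 9
Reactants: 22 (1R,4aS,8aS)-1-[(E)-5-hydroxy-3-methylpent-3-en-1-yl]-5,5,8a-trimethyl-1,4,4a,5,6,7,8,8a-octahydronaphthalen-2-yl trifluoromethanesulfonate
Product: 23 (1R,4aS,8aS)-1-[(E)-5-hydroxy-3-methylpent-3-en-1-yl]-5,5,8a-trimethyl-1,4,4a,5,6,7,8,8a-octahydronaphthalene-2-carboxylic acid
Conditions: Pd(OAc)2 (5 mol%), dppf, CO (1 atm), H2O, Et3N, DMF, 60 °C
Reagents that add atoms: carbon monoxide, [C-]#[O+]; water, O
Why: Palladium-catalysed hydroxycarbonylation of the vinyl triflate (oxidative addition to zerovalent palladium, CO insertion, hydrolysis of the acyl complex) installs C17 as the acid with the alkene fixed at C7=C8; the free allylic alcohol does not ionise.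

Step 10
Reactants: 23 (1R,4aS,8aS)-1-[(E)-5-hydroxy-3-methylpent-3-en-1-yl]-5,5,8a-trimethyl-1,4,4a,5,6,7,8,8a-octahydronaphthalene-2-carboxylic acid
Product: 24 (1R,4aS,8aS)-1-[(E)-5-acetoxy-3-methylpent-3-en-1-yl]-5,5,8a-trimethyl-1,4,4a,5,6,7,8,8a-octahydronaphthalene-2-carboxylic acid
Conditions: vinyl acetate, immobilised Candida antarctica lipase B, t-BuOMe, 30 °C
Reagents that add atoms: vinyl acetate, C=COC(C)=O
Why: Lipase-catalysed transesterification acylates only the primary allylic alcohol (the hindered conjugated acid is not an acyl donor) and is irreversible because the leaving enol becomes acetaldehyde.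

**Compound list**
1 | 1-chloro-3-methylbut-2-ene (prenyl chloride) | CC(C)=CCCl | starting material
2 | (3-methylbut-2-en-1-yl)magnesium chloride | CC(C)=CC[Mg]Cl | intermediate
3 | trimethyl(3-methylbut-2-en-1-yl)silane | CC(C)=CC[Si](C)(C)C | intermediate
4 | 2-methylcyclopent-2-en-1-one | CC1=CCCC1=O | starting material
5 | 3-bromoprop-1-ene (allyl bromide) | C=CCBr | starting material
6 | trimethyl{[(3S)-2-methyl-3-(2-methylbut-3-en-2-yl)cyclopent-1-en-1-yl]oxy}silane | C=CC(C)(C)[C@@H]1CCC(O[Si](C)(C)C)=C1C | intermediate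
7 | lithium (3S)-2-methyl-3-(2-methylbut-3-en-2-yl)cyclopent-1-en-1-olate | C=CC(C)(C)[C@@H]1CCC(O[Li])=C1C | intermediate
8 | (2S,3S)-2-methyl-3-(2-methylbut-3-en-2-yl)-2-(prop-2-en-1-yl)cyclopentan-1-one (allyl trans to the 3-substituent) | O=C1CC[C@@H](C(C)(C)C=C)[C@]1(C)CC=C | intermediate
9 | (3aS,7aS)-4,4,7a-trimethyl-2,3,3a,4,7,7a-hexahydro-1H-inden-1-one (trans-fused) | O=C1CC[C@H]2C(C)(C)C=CC[C@]12C | intermediate
10 | (3aS,7aS)-4,4,7a-trimethyloctahydro-1H-inden-1-one (trans-fused) | O=C1CC[C@H]2C(C)(C)CCC[C@]12C | intermediate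
11 | 1,3-dichloroprop-1-ene (E/Z mixture) | ClC=CCCl | starting material
12 | (3-chloroprop-2-en-1-yl)zinc chloride | ClC=CC[Zn]Cl | intermediate
13 | chlorozinc (3aS,7aS)-1-(1-chloroprop-2-en-1-yl)-4,4,7a-trimethyloctahydro-1H-inden-1-olate (epimers at C1 and CHCl) | C=CC(Cl)C1(O[Zn]Cl)CC[C@H]2C(C)(C)CCC[C@]12C | intermediate
14 | (1R,4aS,8aS)-1-ethenyl-5,5,8a-trimethyloctahydronaphthalen-2(1H)-one (trans-decalin, vinyl equatorial; any C1 epimer converges in step 6) | C=C[C@H]1C(=O)CC[C@H]2C(C)(C)CCC[C@]12C | intermediate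
15 | methyl 3-oxobutanoate | COC(=O)CC(C)=O | starting material
16 | tetramethylammonium (E)-4-methoxy-4-oxobut-2-en-2-olate | COC(=O)/C=C(\C)[O-].C[N+](C)(C)C | intermediate
17 | methyl (E)-3-{[(trifluoromethyl)sulfonyl]oxy}but-2-enoate | COC(=O)/C=C(\C)OS(=O)(=O)C(F)(F)F | intermediate
18 | (1R,4aS,8aS)-1-[2-(9-borabicyclo[3.3.1]nonan-9-yl)ethyl]-5,5,8a-trimethyloctahydronaphthalen-2(1H)-one | B1(C2CCCC1CCC2)CC[C@H]1C(=O)CC[C@H]2C(C)(C)CCC[C@]12C | intermediate
19 | methyl (E)-3-methyl-5-[(1R,4aS,8aS)-5,5,8a-trimethyl-2-oxodecahydronaphthalen-1-yl]pent-2-enoate | COC(=O)/C=C(\C)CC[C@H]1C(=O)CC[C@H]2C(C)(C)CCC[C@]12C | intermediate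
20 | potassium (1R,4aS,8aS)-1-[(E)-5-methoxy-3-methyl-5-oxopent-3-en-1-yl]-5,5,8a-trimethyl-1,4,4a,5,6,7,8,8a-octahydronaphthalen-2-olate | COC(=O)/C=C(\C)CC[C@H]1C(O[K])=CC[C@H]2C(C)(C)CCC[C@]12C | intermediate
21 | methyl (E)-3-methyl-5-[(1R,4aS,8aS)-5,5,8a-trimethyl-2-{[(trifluoromethyl)sulfonyl]oxy}-1,4,4a,5,6,7,8,8a-octahydronaphthalen-1-yl]pent-2-enoate | COC(=O)/C=C(\C)CC[C@H]1C(OS(=O)(=O)C(F)(F)F)=CC[C@H]2C(C)(C)CCC[C@]12C | intermediate
22 | (1R,4aS,8aS)-1-[(E)-5-hydroxy-3-methylpent-3-en-1-yl]-5,5,8a-trimethyl-1,4,4a,5,6,7,8,8a-octahydronaphthalen-2-yl trifluoromethanesulfonate | OC/C=C(\C)CC[C@H]1C(OS(=O)(=O)C(F)(F)F)=CC[C@H]2C(C)(C)CCC[C@]12C | intermediate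
23 | (1R,4aS,8aS)-1-[(E)-5-hydroxy-3-methylpent-3-en-1-yl]-5,5,8a-trimethyl-1,4,4a,5,6,7,8,8a-octahydronaphthalene-2-carboxylic acid | OC/C=C(\C)CC[C@H]1C(C(=O)O)=CC[C@H]2C(C)(C)CCC[C@]12C | intermediate
24 | (1R,4aS,8aS)-1-[(E)-5-acetoxy-3-methylpent-3-en-1-yl]-5,5,8a-trimethyl-1,4,4a,5,6,7,8,8a-octahydronaphthalene-2-carboxylic acid, i.e. (5S,9R,10S,13E)-15-acetoxylabda-7,13-dien-17-oic acid | CC(=O)OC/C=C(\C)CC[C@H]1C(C(=O)O)=CC[C@H]2C(C)(C)CCC[C@]12C | target

**Count**
Total steps: 10. Longest linear sequence: 9 (steps 1–4 and 6–10; step 5 makes the coupling partner).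

**Steps most likely to fail**

Step 2 (new enantioselective conjugate reverse-prenylation; reactivity and ee on an α-methyl enone are untested). Fallback from 4 and 3, returning at 6, by known chemistry: the TiCl4-mediated Hosomi–Sakurai reaction gives the racemic trans ketone, (2S,3R)-2-methyl-3-(2-methylbut-3-en-2-yl)cyclopentan-1-one F1 together with its mirror image (2R,3S)-2-methyl-3-(2-methylbut-3-en-2-yl)cyclopentan-1-one F2. Johnson resolution follows: lithiated (S)-N,S-dimethyl-S-phenylsulfoximine adds to give the diastereomeric β-hydroxysulfoximine from F1 F3 and β-hydroxysulfoximine from F2 F4, which are separated by chromatography. Thermolysis of F3 (toluene, 110 °C) returns enantiopure F1, and thermodynamic enol silylation (Me3SiCl, NaI, Et3N, MeCN) converts it into 6. The MeLi/allyl bromide part of step 2 then follows unchanged.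

Step 4 (new chloroallylation/semipinacol ring expansion; epoxide closure, migration of the wrong carbon, or isomerisation of the α-vinyl ketone could compete).

Step 7 (kinetic enol triflation next to an enoate; γ-deprotonation of the ester or enolisation toward C9 would erode yield). Fallback from 19, returning at 22: i-Bu2AlH reduces both carbonyl groups to the diol F5; TBSCl, imidazole silylates only the primary allylic alcohol to the silyl ether alcohol F6; Dess–Martin periodinane gives the keto silyl ether F7, which carries no acidic ester. KN(SiMe3)2 then PhNTf2, through the potassium enolate F8, gives the enol triflate silyl ether F9, and HF·pyridine removes the silyl group to give 22.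

Further compounds
F1 | step 2 | (2S,3R)-2-methyl-3-(2-methylbut-3-en-2-yl)cyclopentan-1-one | O=C1CC[C@@H](C(C)(C)C=C)[C@@H]1C
F2 | step 2 | (2R,3S)-2-methyl-3-(2-methylbut-3-en-2-yl)cyclopentan-1-one | O=C1CC[C@H](C(C)(C)C=C)[C@H]1C
F3 | step 2 | β-hydroxysulfoximine from F1 and (S)-N,S-dimethyl-S-phenylsulfoximine (carbinol epimers) | OC1(C[S@@](=O)(=NC)c2ccccc2)CC[C@@H](C(C)(C)C=C)[C@@H]1C
F4 | step 2 | β-hydroxysulfoximine from F2 and (S)-N,S-dimethyl-S-phenylsulfoximine (carbinol epimers) | OC1(C[S@@](=O)(=NC)c2ccccc2)CC[C@H](C(C)(C)C=C)[C@H]1C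
F5 | step 7 | (1R,4aS,8aS)-1-[(E)-5-hydroxy-3-methylpent-3-en-1-yl]-5,5,8a-trimethyldecahydronaphthalen-2-ol (C2 epimers) | OC/C=C(\C)CC[C@H]1C(O)CC[C@H]2C(C)(C)CCC[C@]12C
F6 | step 7 | (1R,4aS,8aS)-1-[(E)-5-{[tert-butyl(dimethyl)silyl]oxy}-3-methylpent-3-en-1-yl]-5,5,8a-trimethyldecahydronaphthalen-2-ol (C2 epimers) | CC(C)(C)[Si](C)(C)OC/C=C(\C)CC[C@H]1C(O)CC[C@H]2C(C)(C)CCC[C@]12C
F7 | step 7 | (1R,4aS,8aS)-1-[(E)-5-{[tert-butyl(dimethyl)silyl]oxy}-3-methylpent-3-en-1-yl]-5,5,8a-trimethyloctahydronaphthalen-2(1H)-one | CC(C)(C)[Si](C)(C)OC/C=C(\C)CC[C@H]1C(=O)CC[C@H]2C(C)(C)CCC[C@]12C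
F8 | step 7 | potassium (1R,4aS,8aS)-1-[(E)-5-{[tert-butyl(dimethyl)silyl]oxy}-3-methylpent-3-en-1-yl]-5,5,8a-trimethyl-1,4,4a,5,6,7,8,8a-octahydronaphthalen-2-olate | CC(C)(C)[Si](C)(C)OC/C=C(\C)CC[C@H]1C(O[K])=CC[C@H]2C(C)(C)CCC[C@]12C
F9 | step 7 | (1R,4aS,8aS)-1-[(E)-5-{[tert-butyl(dimethyl)silyl]oxy}-3-methylpent-3-en-1-yl]-5,5,8a-trimethyl-1,4,4a,5,6,7,8,8a-octahydronaphthalen-2-yl trifluoromethanesulfonate | CC(C)(C)[Si](C)(C)OC/C=C(\C)CC[C@H]1C(OS(=O)(=O)C(F)(F)F)=CC[C@H]2C(C)(C)CCC[C@]12C
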